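All runs stem from a simulated flask with made-up constants; the scatter is artificial.

To get the most target from a small charge, the flask is to be stopped at its peak, and here that peak is reckoned from the substrate left and not from the target made.

| flask | substrate | reagent | remark | time |
|---|---|---|---|---|
| teal | 0.75 M | 2.7 M | run made earlier |  |
| amber | 1.5 M | 1.4 M | run made earlier |  |
| flask | 1.5 M | 2.70 M |  | 25 min |

| run | time / min | target / % | substrate / % |
|---|---|---|---|
| teal | 0.667 | 3.1 | 97.3 |
| teal | 2.00 | 45.5 | 51.9 |
| teal | 5.00 | 75.4 | 0.9 |
| teal | 15.0 | 29.2 | 0 |
| amber | 0.667 | 1.4 | 98.7 |
| amber | 2.00 | 28.6 | 69.8 |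
| amber | 5.00 | 63.1 | 19.7 |
| amber | 15.0 | 29.9 | 9.3 |

(standard deviation of a reading: 0.3 percentage points)

- steps under discussion: substrate + reagent + target -> 2 target; substrate + reagent -> target; target -> over-reaction product

- time, not beyond 25 min, at which the flask holds most target
- the amount of target, in percent of the substrate charged, at that time

Take target as growing on itself and decaying by first order, with the direct step set aside. In the teal run, target falls from 75.4 % to 29.2 % between 5.00 min and 15.0 min, which gives a loss constant kd of 0.0949 min⁻¹. Early in the teal run, ln(c(target)/c(substrate)) climbs at k·c(reagent)·(c(substrate)+c(target)). With reagent near 2.51 M, the readings at 0.667 min and 2.00 min give k = 0.0220 M⁻² s⁻¹.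

With the direct step still set aside, target stops rising when k·c(substrate)·c(reagent) equals kd, so the rule is a break-even product K, c(substrate)·c(reagent) = kd/k = 0.0719 M^2. In the flask, substrate is the limiting reagent, and solving the product, with one reagent used per substrate, gives a fraction of substrate left of 3.81 %, with reagent at 1.26 M.

While the logarithm of the fraction of substrate left falls, c(over-reaction product) grows by K/c(reagent) per unit of that logarithm. Holding reagent at 1.26 M costs 12.5 % of the substrate charged, leaving 83.7 % as target. That is the weak link, since c(reagent) stood higher than this earlier. Integrating with reagent falling gives a loss of 9.99 %, so this reckoning puts the peak of the flask at 86.2 %.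

The forecast, holding that “The runs show slow initial formation that then accelerates”, names 82 % at 2.8 min.

The flask peaks at 2.40 min with 85.7 % of target. Substrate then stands at 4.01 % and reagent at 46.7 % of its own charge, so the product of their concentrations is 0.0759 M^2 against the break-even 0.0719 M^2.

    substrate + reagent + target → 2 target (k = 0.0210 M⁻² s⁻¹)
    substrate + reagent → target (k = 1.20 × 10⁻⁴ M⁻¹ s⁻¹)
    target → over-reaction product (k = 0.00160 s⁻¹)

In the neighbour flask with 0.60 M of substrate and reagent as charged before, the same product gives a fraction of substrate left of 5.62 % and a loss of 15.1 %, hence a reckoned peak of 79.3 %. The computed neighbour reaches 78.8 %.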